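**Plan**

- Numbering (farnesane): C1 is the OCH2 carbon, C2=C3(CH3), C4, C5, ring = C6–C11 with the methylidene on C7, OH on C10 and the gem-dimethyl on C11; the target is (2E,6R,10S). The enabling feature is that ring bond C6–C7 joins the methylidene-bearing carbon to the stereogenic ring CH, while O10 and the C6 side chain stand cis-1,3 across C11, so O10, C4, C5, C6, C11 and C10 can first exist as a six-membered α,β-unsaturated lactone whose β-carbon is C6.
- Retrosynthetic cuts, in order: the ether bond O–C1; C3–C4 (sp2–sp3); ring bond C6–C7 after re-tying O10 to C4 as the lactone; the lactone alkene C5=C6; C10–C11; C8–C9.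
- Forward: a C7–C10 bromo aldehyde is reverse-prenylated, acryloylated and closed by metathesis to the dihydropyranone (first ring). A vinyl radical then closes the carbocycle as a 2-oxabicyclo[3.3.1]nonanone. The lactone is opened to a C4 iodide, the C1–C3 unit is joined by Negishi coupling and the coumarin is attached last.
- Stereochemistry: C10 (S) comes from the (−)-α-pinene-derived prenylborane; C6 (R) is relayed from C10 because the lactone bridge can only be cis; the 2E alkene comes from syn hydrozirconation–iodination and a stereoretentive coupling.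

Key step: step 6

Assumption: (−)-α-pinene of high enantiomeric purity is the source of the borane, and 1-(2-hydroxy-6-methylphenyl)ethan-1-one is taken as the purchasable precursor of the coumarin.

**Route**

Step 1
Reactants: 1 tert-butyl acetate; 2 2,3-dibromopropene
Product: 4 tert-butyl 4-bromopent-4-enoate, via lithium enolate of tert-butyl acetate 3 (not isolated)
Conditions: LiN(i-Pr)2, THF, −78 °C; then 2, −78 → 0 °C
Reagents that add atoms: none
Why: Ester enolate alkylation: the lithium enolate of the tert-butyl ester resists self-condensation at −78 °C and displaces the allylic bromide of 2 (SN2), the vinylic C–Br bond being inert.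

Step 2
Reactants: 4 tert-butyl 4-bromopent-4-enoate
Product: 5 4-bromopent-4-enal
Conditions: i-Bu2AlH (1.1 equiv), CH2Cl2, −78 °C; then MeOH, aq. potassium sodium tartrate
Reagents that add atoms: none
Why: Partial ester reduction with i-Bu2AlH: the tetrahedral aluminium alkoxide of the bulky ester should persist at −78 °C and release the aldehyde only on work-up, so over-reduction is avoided and the vinyl bromide is untouched.

Step 3
Reactants: 5 4-bromopent-4-enal; 6 3-methylbuta-1,2-diene
Product: 9 (4S)-7-bromo-3,3-dimethylocta-1,7-dien-4-ol, via 3,3-dimethylallyl(diisopinocampheyl)borane 7 (not isolated), via homoallyl diisopinocampheylborinate 8 (not isolated)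
Conditions: Ipc2BH prepared from (−)-α-pinene, 6, THF, −25 °C; then 5, −78 °C; then aq. NaOH, H2O2, 0 °C → rt
Reagents that add atoms: none
Why: Asymmetric allylboration (Brown reverse prenylation): hydroboration of the allene at its terminal CH2 gives the 3,3-dimethylallylborane, which transfers its γ-carbon to the aldehyde through a closed chair transition state in which the isopinocampheyl groups from (−)-α-pinene direct attack to the Re face, setting C10 as S beside the new quaternary C11; alkaline peroxide then cleaves the borinate.

Step 4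
Reactants: 9 (4S)-7-bromo-3,3-dimethylocta-1,7-dien-4-ol; 10 acryloyl chloride
Product: 11 (4S)-7-bromo-3,3-dimethylocta-1,7-dien-4-yl prop-2-enoate
Conditions: i-Pr2NEt, DMAP (cat.), CH2Cl2, 0 °C → rt
Reagents that add atoms: none
Why: DMAP-catalysed O-acylation with an acid chloride, a reaction that tolerates secondary alcohols flanked by a quaternary carbon; the stereocentre is not involved.

Step 5
Reactants: 11 (4S)-7-bromo-3,3-dimethylocta-1,7-dien-4-yl prop-2-enoate
Product: 12 (6S)-6-(3-bromobut-3-en-1-yl)-5,5-dimethyl-5,6-dihydro-2H-pyran-2-one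
Conditions: second-generation Grubbs catalyst RuCl2(=CHPh)(H2IMes)(PCy3) (5 mol %), toluene (0.005 M), 80 °C
Reagents that add atoms: none
Why: Ring-closing olefin metathesis of an acrylate with a monosubstituted alkene should give the 5,6-dihydropyran-2-one with loss of ethene, helped by the gem-dimethyl group, while the 1,1-disubstituted, electron-poor bromoalkene does not engage the ruthenium carbene.

Step 6
Reactants: 12 (6S)-6-(3-bromobut-3-en-1-yl)-5,5-dimethyl-5,6-dihydro-2H-pyran-2-one
Product: 13 (1S,5R)-9,9-dimethyl-6-methylidene-2-oxabicyclo[3.3.1]nonan-3-one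
Conditions: Bu3SnH (1.3 equiv) and AIBN (0.2 equiv) added by syringe pump over 8 h, toluene (0.005 M), 90 °C
Reagents that add atoms: none
Why: The stannyl radical abstracts bromine from the 2-bromoalkene to give the sigma vinyl radical at C7, which adds to the lactone β-carbon C6 and leaves an ester-stabilised radical at C5 that takes hydrogen from Bu3SnH and carries the chain. The closest known reaction type is the Bu3SnH-mediated conjugate cyclisation of vinyl radicals from 2-bromo-1-alkenes onto enoates and enones, including closures that bridge a six-membered ring to a bicyclo[3.3.1]nonane. The cyclohexane C6–C11 closes in the 6-exo-trig mode through a chair transition state with the bromobutenyl chain axial on the half-chair lactone, a position that costs little because the two ring atoms 1,3 to C10 (the carbonyl carbon and the β-carbon) are sp2 and carry no axial substituent. The new stereocentre C6 is controlled by the tether: the three-atom O–C(=O)–CH2 bridge can span C10 and C6 only on one face, so S at C10 dictates R at C6 and the oxygen and the future side chain end up cis. The step needs ring closure to outrun direct reduction of the vinyl radical and attack at the β- rather than the α-carbon; high dilution with slow stannane addition should secure the first, and the six- versus seven-membered ring size together with the stabilised α-acyl radical secures the second. The fifth atoms from C7 (quaternary C11 and the ring oxygen) bear no hydrogen, which closes off 1,5-hydrogen transfer, and the exocyclic methylene arises directly from the vinyl radical.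

Step 7
Reactants: 13 (1S,5R)-9,9-dimethyl-6-methylidene-2-oxabicyclo[3.3.1]nonan-3-one
Product: 14 (1S,3R)-3-(2-hydroxyethyl)-2,2-dimethyl-4-methylidenecyclohexan-1-ol
Conditions: LiAlH4, THF, 0 °C → rt; then H2O, aq. NaOH
Reagents that add atoms: none
Why: Hydride reduction of a lactone to the diol; neither stereocentre is touched and the isolated alkene is inert.

Step 8
Reactants: 14 (1S,3R)-3-(2-hydroxyethyl)-2,2-dimethyl-4-methylidenecyclohexan-1-ol
Product: 15 (1S,3R)-3-(2-iodoethyl)-2,2-dimethyl-4-methylidenecyclohexan-1-ol
Conditions: PPh3, I2, imidazole, CH2Cl2, 0 °C (I2 added to PPh3 and imidazole before 14)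
Reagents that add atoms: iodine, II
Why: Appel-type iodination: the preformed iodophosphonium salt activates the unhindered primary alcohol in preference to the secondary alcohol next to the quaternary carbon, and with no free iodine present the alkene should not undergo iodoetherification.

Step 9
Reactants: 15 (1S,3R)-3-(2-iodoethyl)-2,2-dimethyl-4-methylidenecyclohexan-1-ol
Product: 16 triethyl{[(1S,3R)-3-(2-iodoethyl)-2,2-dimethyl-4-methylidenecyclohexyl]oxy}silane
Conditions: Et3SiOTf, 2,6-lutidine, CH2Cl2, −78 → 0 °C
Reagents that add atoms: triethylsilyl trifluoromethanesulfonate, CC[Si](CC)(CC)OS(=O)(=O)C(F)(F)F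
Why: Silylation with a silyl triflate and a hindered pyridine base protects the congested secondary alcohol, so that no acidic proton can quench the organozinc made in step 12.

Step 10
Reactants: 17 but-2-yn-1-ol
Product: 18 tert-butyl(but-2-yn-1-yloxy)dimethylsilane
Conditions: t-BuMe2SiCl, imidazole, CH2Cl2, rt
Reagents that add atoms: tert-butyldimethylsilyl chloride, CC(C)(C)[Si](C)(C)Cl
Why: Standard silylation of a primary propargylic alcohol.

Step 11
Reactants: 18 tert-butyl(but-2-yn-1-yloxy)dimethylsilane
Product: 20 tert-butyl{[(2E)-3-iodobut-2-en-1-yl]oxy}dimethylsilane, via (E)-alkenylzirconocene chloride 19 (not isolated)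
Conditions: Cp2Zr(H)Cl (2 equiv), THF, 50 °C; then I2, THF, 0 °C
Reagents that add atoms: iodine, II
Why: Hydrozirconation–iodination: syn addition of Zr–H, with excess reagent and warming equilibrating zirconium to the less hindered methyl-bearing carbon, followed by iodinolysis with retention, should give the (E)-3-iodoalkene.

Step 12
Reactants: 16 triethyl{[(1S,3R)-3-(2-iodoethyl)-2,2-dimethyl-4-methylidenecyclohexyl]oxy}silane; 20 tert-butyl{[(2E)-3-iodobut-2-en-1-yl]oxy}dimethylsilane
Product: 22 tert-butyl{[(2E)-5-[(1R,3S)-2,2-dimethyl-6-methylidene-3-(triethylsilyloxy)cyclohexyl]-3-methylpent-2-en-1-yl]oxy}dimethylsilane, via alkylzinc iodide 21 (not isolated)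
Conditions: Zn dust (activated with BrCH2CH2Br, Me3SiCl), LiCl, THF, 40 °C; then 20, PdCl2(dppf) (5 mol %), THF, rt
Reagents that add atoms: none
Why: Direct zinc insertion into the primary C–I bond followed by Negishi sp3–sp2 cross-coupling, in which zerovalent palladium adds to the alkenyl iodide, transmetalates and eliminates with retention, so the 2E geometry of 20 is carried over and the allylic silyl ether is not ionised.

Step 13
Reactants: 22 tert-butyl{[(2E)-5-[(1R,3S)-2,2-dimethyl-6-methylidene-3-(triethylsilyloxy)cyclohexyl]-3-methylpent-2-en-1-yl]oxy}dimethylsilane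
Product: 23 (1S,3R)-3-[(3E)-5-hydroxy-3-methylpent-3-en-1-yl]-2,2-dimethyl-4-methylidenecyclohexan-1-ol
Conditions: Bu4NF, THF, rt → 40 °C
Reagents that add atoms: none
Why: Fluoride-mediated cleavage of both silyl ethers in one operation, under conditions that leave the two alkenes and the stereocentres alone.

Step 14
Reactants: 24 1-(2-hydroxy-6-methylphenyl)ethan-1-one
Product: 25 4-hydroxy-5-methyl-2H-chromen-2-one
Conditions: NaH, (EtO)2CO, toluene, 110 °C; then aq. HCl
Reagents that add atoms: diethyl carbonate, CCOC(=O)OCC
Why: Claisen-type C-acylation of the ketone enolate with diethyl carbonate followed by lactonisation onto the phenoxide, the standard construction of 4-hydroxycoumarins.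

Step 15
Reactants: 23 (1S,3R)-3-[(3E)-5-hydroxy-3-methylpent-3-en-1-yl]-2,2-dimethyl-4-methylidenecyclohexan-1-ol; 25 4-hydroxy-5-methyl-2H-chromen-2-one
Product: 26 4-{[(2E)-5-[(1R,3S)-3-hydroxy-2,2-dimethyl-6-methylidenecyclohexyl]-3-methylpent-2-en-1-yl]oxy}-5-methyl-2H-chromen-2-one
Conditions: PPh3, DIAD, THF, 0 °C → rt
Reagents that add atoms: none
Why: Mitsunobu etherification: the acidic enol of 25 should be alkylated on O4 by the alkoxyphosphonium ion of the primary allylic alcohol (SN2), while the secondary alcohol beside the quaternary carbon is too hindered to be activated.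

**Compound list**

1 | tert-butyl acetate | CC(=O)OC(C)(C)C | starting material
2 | 2,3-dibromopropene | C=C(Br)CBr | starting material
3 | lithium enolate of tert-butyl acetate | C=C(O[Li])OC(C)(C)C | intermediate (not isolated)
4 | tert-butyl 4-bromopent-4-enoate | C=C(Br)CCC(=O)OC(C)(C)C | intermediate
5 | 4-bromopent-4-enal | C=C(Br)CCC=O | intermediate
6 | 3-methylbuta-1,2-diene | CC(C)=C=C | starting material
7 | 3,3-dimethylallyl(diisopinocampheyl)borane, isopinocampheyl groups from (−)-α-pinene | CC(C)=CCB([C@H]1C[C@H]2C[C@@H]([C@@H]1C)C2(C)C)[C@H]1C[C@H]2C[C@@H]([C@@H]1C)C2(C)C | intermediate (not isolated)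
8 | (4S)-7-bromo-3,3-dimethylocta-1,7-dien-4-yl diisopinocampheylborinate | C=C(Br)CC[C@H](OB([C@H]1C[C@H]2C[C@@H]([C@@H]1C)C2(C)C)[C@H]1C[C@H]2C[C@@H]([C@@H]1C)C2(C)C)C(C)(C)C=C | intermediate (not isolated)
9 | (4S)-7-bromo-3,3-dimethylocta-1,7-dien-4-ol | C=C(Br)CC[C@H](O)C(C)(C)C=C | intermediate
10 | acryloyl chloride | C=CC(Cl)=O | starting material
11 | (4S)-7-bromo-3,3-dimethylocta-1,7-dien-4-yl prop-2-enoate | C=C(Br)CC[C@H](OC(=O)C=C)C(C)(C)C=C | intermediate
12 | (6S)-6-(3-bromobut-3-en-1-yl)-5,5-dimethyl-5,6-dihydro-2H-pyran-2-one | C=C(Br)CC[C@@H]1OC(=O)C=CC1(C)C | intermediate (key-step precursor)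
13 | (1S,5R)-9,9-dimethyl-6-methylidene-2-oxabicyclo[3.3.1]nonan-3-one | C=C1CC[C@@H]2OC(=O)C[C@H]1C2(C)C | intermediate (key-step product)
14 | (1S,3R)-3-(2-hydroxyethyl)-2,2-dimethyl-4-methylidenecyclohexan-1-ol | C=C1CC[C@H](O)C(C)(C)[C@@H]1CCO | intermediate
15 | (1S,3R)-3-(2-iodoethyl)-2,2-dimethyl-4-methylidenecyclohexan-1-ol | C=C1CC[C@H](O)C(C)(C)[C@@H]1CCI | intermediate
16 | triethyl{[(1S,3R)-3-(2-iodoethyl)-2,2-dimethyl-4-methylidenecyclohexyl]oxy}silane | C=C1CC[C@H](O[Si](CC)(CC)CC)C(C)(C)[C@@H]1CCI | intermediate
17 | but-2-yn-1-ol | CC#CCO | starting material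
18 | tert-butyl(but-2-yn-1-yloxy)dimethylsilane | CC#CCO[Si](C)(C)C(C)(C)C | intermediate
19 | chloro{(2E)-4-[(tert-butyldimethylsilyl)oxy]but-2-en-2-yl}zirconocene (cyclopentadienyl rings drawn sigma-bonded) | C/C(=C\CO[Si](C)(C)C(C)(C)C)[Zr](Cl)(C1C=CC=C1)C1C=CC=C1 | intermediate (not isolated)
20 | tert-butyl{[(2E)-3-iodobut-2-en-1-yl]oxy}dimethylsilane | C/C(I)=C\CO[Si](C)(C)C(C)(C)C | intermediate
21 | {2-[(1R,3S)-2,2-dimethyl-6-methylidene-3-(triethylsilyloxy)cyclohexyl]ethyl}zinc iodide | C=C1CC[C@H](O[Si](CC)(CC)CC)C(C)(C)[C@@H]1CC[Zn]I | intermediate (not isolated)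
22 | tert-butyl{[(2E)-5-[(1R,3S)-2,2-dimethyl-6-methylidene-3-(triethylsilyloxy)cyclohexyl]-3-methylpent-2-en-1-yl]oxy}dimethylsilane | C=C1CC[C@H](O[Si](CC)(CC)CC)C(C)(C)[C@@H]1CC/C(C)=C/CO[Si](C)(C)C(C)(C)C | intermediate
23 | (1S,3R)-3-[(3E)-5-hydroxy-3-methylpent-3-en-1-yl]-2,2-dimethyl-4-methylidenecyclohexan-1-ol | C=C1CC[C@H](O)C(C)(C)[C@@H]1CC/C(C)=C/CO | intermediate
24 | 1-(2-hydroxy-6-methylphenyl)ethan-1-one | CC(=O)c1c(C)cccc1O | starting material
25 | 4-hydroxy-5-methyl-2H-chromen-2-one | Cc1cccc2oc(=O)cc(O)c12 | intermediate
26 | 4-{[(2E)-5-[(1R,3S)-3-hydroxy-2,2-dimethyl-6-methylidenecyclohexyl]-3-methylpent-2-en-1-yl]oxy}-5-methyl-2H-chromen-2-one (CNP0172901.1) | C=C1CC[C@H](O)C(C)(C)[C@@H]1CC/C(C)=C/COc1cc(=O)oc2cccc(C)c12 | target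

**Count**

Total steps: 15. Longest linear sequence: 12 steps (steps 1–9, 12, 13 and 15); steps 10–11 and step 14 are side branches.

**Steps most likely to fail**

Step 6. The vinyl radical may take hydrogen from the stannane before it reaches the lactone β-carbon, so that simple debromination competes with ring closure. The fallback sets out from 12 and makes the same C6–C7 bond without a free radical, by a reductive Heck cyclisation (Pd(OAc)2, PPh3, HCO2Na, Et4NCl, DMF, 80 °C). Zerovalent palladium inserts into the C–Br bond and the alkenylpalladium adds syn across the lactone alkene from the tethered face. The only β-hydrogen sits at the incipient bridgehead, so the palladium enolate should be reduced by formate instead of eliminating. The route is rejoined at 13 and no new compound arises (F0).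

Step 5. The ruthenium carbene may load poorly on the neopentyl-type vinyl group and decompose on the acrylate, so that closure stalls or oligomers form. The fallback sets out from 9. Esterification with diethylphosphonoacetic acid (DCC, DMAP, CH2Cl2) would give (4S)-7-bromo-3,3-dimethylocta-1,7-dien-4-yl 2-(diethoxyphosphoryl)acetate F1. OsO4 (cat.) with N-methylmorpholine N-oxide should dihydroxylate the monosubstituted alkene in preference to the deactivated bromoalkene, giving (4S)-7-bromo-1,2-dihydroxy-3,3-dimethyloct-7-en-4-yl 2-(diethoxyphosphoryl)acetate F2. NaIO4 then cleaves the diol to (3S)-6-bromo-2,2-dimethyl-1-oxohept-6-en-3-yl 2-(diethoxyphosphoryl)acetate F3. An intramolecular Horner–Wadsworth–Emmons olefination (LiCl, i-Pr2NEt, MeCN, rt) closes the lactone ring with the cis alkene and rejoins the route at 12.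

Step 15. The ambident coumarin anion may be alkylated at C3 or at the lactone carbonyl oxygen, or the allylic phosphonium ion may be attacked with allylic transposition. The fallback reverses the roles of the partners. Compound 25 is converted with POCl3 (Et3N, 90 °C) into 4-chloro-5-methyl-2H-chromen-2-one F4. The sodium alkoxide of the primary allylic alcohol of 23 (NaH, 1 equiv, THF, 0 °C) then displaces chloride by addition–elimination at C4, which can only give the O4 ether. The route is rejoined at 26.

Further compounds
F0 | step 6 | none | none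
F1 | step 5 | (4S)-7-bromo-3,3-dimethylocta-1,7-dien-4-yl 2-(diethoxyphosphoryl)acetate | C=C(Br)CC[C@H](OC(=O)CP(=O)(OCC)OCC)C(C)(C)C=C
F2 | step 5 | (4S)-7-bromo-1,2-dihydroxy-3,3-dimethyloct-7-en-4-yl 2-(diethoxyphosphoryl)acetate (mixture at C2) | C=C(Br)CC[C@H](OC(=O)CP(=O)(OCC)OCC)C(C)(C)C(O)CO
F3 | step 5 | (3S)-6-bromo-2,2-dimethyl-1-oxohept-6-en-3-yl 2-(diethoxyphosphoryl)acetate | C=C(Br)CC[C@H](OC(=O)CP(=O)(OCC)OCC)C(C)(C)C=O
F4 | step 15 | 4-chloro-5-methyl-2H-chromen-2-one | Cc1cccc2oc(=O)cc(Cl)c12
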